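**Retrosynthetic overview**
The last cut removes two benzyl groups, the C1' ester of ring B and the 2-O ether of ring A, in a single hydrogenolysis, so the depside is assembled as its dibenzyl derivative.
The strategy rests on ring B. C2' (free OH), C3' (CH3) and C4' (O-aroyl) are three neighbouring ring carbons, a 1-hydroxy-2-alkyl-3-acyloxy pattern that a propargyl ester 1,2-shift plus CO insertion produces in one operation. Ring B is therefore opened at O–C4', C2'–C3' and C1'–C2' to CO (the future C2') and an acyclic (E)-enynyl ester whose acyl group is already ring A, so the depside ester is the migrating group.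
That ester is cut at its alkyl C–O bond (Mitsunobu) into the ring A acid and a C8 enynol, the latter made from 3-methylbut-2-enoic acid by benzylation, SeO2 oxidation and propynyl Grignard addition.
Ring A is bought as methyl orsellinate and only decorated (4-O-methylation, ortho-formylation at C3, 2-O-benzylation, ester cleavage under acetal cover). Ring A is thus present from the start, and ring B is closed in the penultimate step.
Key step: step 10

Assumption: baeomycesic acid has no stereocentre, so the carbinol carbon of the enynol and of its aroate is carried racemic. The only stereochemical element to be set is the E geometry of the enoate.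

**Step 1**
Reactants: 1 3-methylbut-2-enoic acid; 2 benzyl bromide
Product: 3 benzyl 3-methylbut-2-enoate
Conditions: K2CO3, DMF, rt
Reagents that add atoms: benzyl bromide 2, BrCc1ccccc1
Why: Carboxylate O-alkylation (SN2) with a benzylic bromide is fast at room temperature and installs the ester that the last step removes by hydrogenolysis.

**Step 2**
Reactants: 3 benzyl 3-methylbut-2-enoate
Product: 4 benzyl (E)-3-methyl-4-oxobut-2-enoate
Conditions: SeO2 (1.2 equiv), 1,4-dioxane, reflux
Reagents that add atoms: selenium dioxide, O=[Se]=O
Why: The Riley allylic oxidation (ene reaction, then [2,3]-sigmatropic shift) attacks the methyl group trans to the ester of the trisubstituted alkene and runs on to the aldehyde, a behaviour known for the simple alkyl esters of this acid, so the E geometry needed in the key step is set here.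

**Step 3**
Reactants: 4 benzyl (E)-3-methyl-4-oxobut-2-enoate; 5 prop-1-ynylmagnesium bromide
Product: 6 racemic benzyl (E)-4-hydroxy-3-methylhept-2-en-5-ynoate
Conditions: THF, −78 °C; then aq. NH4Cl
Reagents that add atoms: prop-1-ynylmagnesium bromide 5, CC#C[Mg]Br
Why: 1,2-Addition of an alkynyl Grignard reagent to the aldehyde outruns ester attack and conjugate addition at −78 °C; the new carbinol centre forms racemic, which is harmless because it becomes aromatic C5', and the E alkene keeps the alkoxide away from the ester so that no butenolide can form.

**Step 4**
Reactants: 7 methyl 2,4-dihydroxy-6-methylbenzoate (methyl orsellinate)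
Product: 8 methyl 2-hydroxy-4-methoxy-6-methylbenzoate
Conditions: MeI (1.05 equiv), K2CO3 (1.1 equiv), acetone, reflux
Reagents that add atoms: iodomethane, CI
Why: Williamson etherification with one equivalent of MeI takes the free 4-OH, because the 2-OH is hydrogen-bonded to the ester carbonyl and is the less acidic and more shielded phenol.

**Step 5**
Reactants: 8 methyl 2-hydroxy-4-methoxy-6-methylbenzoate
Product: 9 methyl 3-formyl-2-hydroxy-4-methoxy-6-methylbenzoate
Conditions: MgCl2, Et3N, (CH2O)n, MeCN, reflux; then 1 M HCl
Reagents that add atoms: paraformaldehyde (reacts as formaldehyde), C=O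
Why: The Casnati–Skattebøl ortho-formylation delivers formaldehyde within the chloromagnesium phenoxide (ArOMgCl) to an ortho carbon only, C3 is the single open ortho position of the 2-OH (C1 bears the ester), and a second formaldehyde accepts hydride to give the aldehyde.

**Step 6**
Reactants: 9 methyl 3-formyl-2-hydroxy-4-methoxy-6-methylbenzoate; 2 benzyl bromide
Product: 10 methyl 2-benzyloxy-3-formyl-4-methoxy-6-methylbenzoate
Conditions: K2CO3, DMF, 60 °C
Reagents that add atoms: benzyl bromide 2, BrCc1ccccc1
Why: Williamson benzylation of the acidic phenol between two carbonyl groups needs only K2CO3 in a dipolar solvent with gentle heating, and it masks the one OH that could quench the carbene or the ketene of the key step.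

**Step 7**
Reactants: 10 methyl 2-benzyloxy-3-formyl-4-methoxy-6-methylbenzoate
Product: 11 methyl 2-benzyloxy-3-(dimethoxymethyl)-4-methoxy-6-methylbenzoate
Conditions: HC(OMe)3, p-TsOH·H2O (cat.), MeOH, rt; then Et3N
Reagents that add atoms: trimethyl orthoformate, COC(OC)OC
Why: Acid-catalysed acetalisation driven by the orthoester is easy for an aldehyde with two donor ortho oxygens, and it shields the formyl group from hot hydroxide (Cannizzaro reaction, deformylation, SNAr at the activated C2 and C4 ethers) in the next step.

**Step 8**
Reactants: 11 methyl 2-benzyloxy-3-(dimethoxymethyl)-4-methoxy-6-methylbenzoate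
Product: 13 2-benzyloxy-3-formyl-4-methoxy-6-methylbenzoic acid, via potassium acetal carboxylate 12 (not isolated)
Conditions: KOH (excess), MeOH–H2O, reflux; then 1 M HCl, THF, rt
Reagents that add atoms: potassium hydroxide, [K+].[OH-]; water, O
Why: Saponification (BAc2) of the doubly ortho-substituted methyl ester needs hot concentrated KOH, which the ethers and the acetal tolerate, and the acidification that frees the acid also hydrolyses the very labile electron-rich dimethyl acetal back to the aldehyde.

**Step 9**
Reactants: 6 racemic benzyl (E)-4-hydroxy-3-methylhept-2-en-5-ynoate; 13 2-benzyloxy-3-formyl-4-methoxy-6-methylbenzoic acid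
Product: 14 racemic benzyl (E)-4-[(2-benzyloxy-3-formyl-4-methoxy-6-methylbenzoyl)oxy]-3-methylhept-2-en-5-ynoate
Conditions: PPh3, DIAD, THF, 0 °C to rt
Reagents that add atoms: none
Why: The Mitsunobu esterification forms the alkyl C–O bond with the carboxylate as nucleophile, so the crowded acyl carbon of 13 is never attacked and no base meets the acidic C4–H of 6; inversion at the racemic carbinol is irrelevant, the methyl cap and the acceptor alkene disfavour SN2′ entry, and no β-hydrogen is available for elimination.

**Step 10**
Reactants: 14 racemic benzyl (E)-4-[(2-benzyloxy-3-formyl-4-methoxy-6-methylbenzoyl)oxy]-3-methylhept-2-en-5-ynoate; 15 carbon monoxide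
Product: 19 benzyl 2-O-benzylbaeomycesate, via RhCl(CO)2 vinylcarbene 16 (not isolated), via dienylketene 17 (not isolated), via cyclohexadienone tautomer 18 (not isolated)
Conditions: [RhCl(CO)2]2 (5 mol %), CO (5 atm), ClCH2CH2Cl, 80 °C
Reagents that add atoms: carbon monoxide 15, [C-]#[O+]
Why: Proposed new method: monovalent rhodium bound to the alkyne of 14 lets the aroate carbonyl oxygen attack the inner alkyne carbon (5-exo), and collapse of the resulting dioxolenium ion with cleavage of the old carbinol C–O bond moves the depside oxygen onto the future C4' (1,2-acyloxy shift) and leaves the metal as a carbene on the methyl-bearing C3' in 16. Migratory insertion of CO forms C2'–C3' and gives dienylketene 17, whose ketene carbon bonds to the ester-bearing alkene carbon in a thermal six-electron electrocyclisation (C1'–C2'; this closes the six-membered carbocycle ring B, with H and not CO2Bn on the inner side of the triene because the alkene is E), and enolisation of dienone 18 gives phenol 19 with the CO carbon as C2'–OH. The closest known reaction type is the [RhCl(CO)2]2-catalysed (5+1) carbonylative benzannulation of 3-acyloxy-1,4-enynes to resorcinol monoesters, which is established for terminal alkynes, whereas alkyl-capped alkynes are known to lean toward the 1,3-shift and a (4+1) carbonylation of the vinylallene, so a methyl-capped enyne bearing a large aroate lies outside the shown substrate class. The selectivity needed is thus 1,2- over 1,3-shift, and the substrate offers three aids: the enoate alkene is a better π-acceptor ligand than a plain alkene and should chelate the metal together with the alkyne, which places rhodium on the outer alkyne carbon from where the six-membered rhodacycle can form; the aroate carries para-methoxy and ortho-benzyloxy donors, and donor aroates are known to speed the 1,2-shift in related rhodium cycloadditions; and both shifts are reversible while CO capture followed by aromatisation is not. No stereocentre survives, since the racemic carbinol carbon becomes aromatic C5'–H and the transient sp3 C1' of 18 is lost on enolisation. The two ortho substituents shield the acyl carbon from transfer, the benzyl ether keeps the 2-OH from quenching carbene or ketene, and the aldehyde, flanked on both sides and kept under CO, should not be decarbonylated at 80 °C.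

**Step 11**
Reactants: 19 benzyl 2-O-benzylbaeomycesate
Product: 20 baeomycesic acid
Conditions: H2 (1 atm), 10% Pd/C, EtOAc, rt
Reagents that add atoms: none
Why: Catalytic hydrogenolysis cleaves both benzylic C–O bonds under neutral conditions that leave the depside ester alone, and the aldehyde, a hydrogen-bonded vinylogous ester between two oxygen substituents, is reduced much more slowly, so the reaction is stopped after uptake of two equivalents of H2.

**Compound list**
1 | 3-methylbut-2-enoic acid | CC(C)=CC(=O)O | starting material
2 | benzyl bromide | BrCc1ccccc1 | starting material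
3 | benzyl 3-methylbut-2-enoate | CC(C)=CC(=O)OCc1ccccc1 | intermediate
4 | benzyl (E)-3-methyl-4-oxobut-2-enoate | O=C/C(C)=C/C(=O)OCc1ccccc1 | intermediate
5 | prop-1-ynylmagnesium bromide | CC#C[Mg]Br | starting material
6 | racemic benzyl (E)-4-hydroxy-3-methylhept-2-en-5-ynoate | CC#CC(O)/C(C)=C/C(=O)OCc1ccccc1 | intermediate
7 | methyl 2,4-dihydroxy-6-methylbenzoate (methyl orsellinate) | COC(=O)c1c(C)cc(O)cc1O | starting material
8 | methyl 2-hydroxy-4-methoxy-6-methylbenzoate | COC(=O)c1c(C)cc(OC)cc1O | intermediate
9 | methyl 3-formyl-2-hydroxy-4-methoxy-6-methylbenzoate | COC(=O)c1c(C)cc(OC)c(C=O)c1O | intermediate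
10 | methyl 2-benzyloxy-3-formyl-4-methoxy-6-methylbenzoate | COC(=O)c1c(C)cc(OC)c(C=O)c1OCc1ccccc1 | intermediate
11 | methyl 2-benzyloxy-3-(dimethoxymethyl)-4-methoxy-6-methylbenzoate | COC(=O)c1c(C)cc(OC)c(C(OC)OC)c1OCc1ccccc1 | intermediate
12 | potassium 2-benzyloxy-3-(dimethoxymethyl)-4-methoxy-6-methylbenzoate (not isolated) | [K+].[O-]C(=O)c1c(C)cc(OC)c(C(OC)OC)c1OCc1ccccc1 | intermediate
13 | 2-benzyloxy-3-formyl-4-methoxy-6-methylbenzoic acid | COc1cc(C)c(C(=O)O)c(OCc2ccccc2)c1C=O | intermediate
14 | racemic benzyl (E)-4-[(2-benzyloxy-3-formyl-4-methoxy-6-methylbenzoyl)oxy]-3-methylhept-2-en-5-ynoate | CC#CC(OC(=O)c1c(C)cc(OC)c(C=O)c1OCc1ccccc1)/C(C)=C/C(=O)OCc1ccccc1 | intermediate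
15 | carbon monoxide | [C-]#[O+] | starting material
16 | RhCl(CO)2 carbene complex at C6 of benzyl (2E,4E)-5-(aroyloxy)-3-methylhepta-2,4-dienoate, aroyl = 2-benzyloxy-3-formyl-4-methoxy-6-methylbenzoyl (not isolated; ligand count on rhodium nominal) | CC(=[Rh](Cl)(=C=O)=C=O)/C(OC(=O)c1c(C)cc(OC)c(C=O)c1OCc1ccccc1)=C\C(C)=C\C(=O)OCc1ccccc1 | intermediate
17 | benzyl (2E,4E)-5-(aroyloxy)-3,6-dimethyl-7-oxohepta-2,4,6-trienoate, same aroyl group (dienylketene, not isolated) | CC(=C=O)/C(OC(=O)c1c(C)cc(OC)c(C=O)c1OCc1ccccc1)=C\C(C)=C\C(=O)OCc1ccccc1 | intermediate
18 | racemic benzyl 4-(aroyloxy)-3,6-dimethyl-2-oxocyclohexa-3,5-diene-1-carboxylate, same aroyl group (not isolated) | CC1=C(OC(=O)c2c(C)cc(OC)c(C=O)c2OCc2ccccc2)C=C(C)C(C(=O)OCc2ccccc2)C1=O | intermediate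
19 | benzyl 2-O-benzylbaeomycesate (benzyl 4-[(2-benzyloxy-3-formyl-4-methoxy-6-methylbenzoyl)oxy]-2-hydroxy-3,6-dimethylbenzoate) | COc1cc(C)c(C(=O)Oc2cc(C)c(C(=O)OCc3ccccc3)c(O)c2C)c(OCc2ccccc2)c1C=O | intermediate
20 | baeomycesic acid | COc1cc(C)c(C(=O)Oc2cc(C)c(C(=O)O)c(O)c2C)c(O)c1C=O | target

**Step count**
Total step count: 11.
Longest linear sequence: 8 (steps 4 to 11, from methyl orsellinate). The enynol branch (steps 1 to 3) joins at step 9.

**Steps most likely to fail**

**Risk 1, step 10.**
- What may go wrong: the aroate may shift 1,3 to the methyl-bearing alkyne carbon instead of 1,2. Carbonylation of the resulting vinylallene in the (4+1) sense would then consume the material.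
- The carbene may also close to a five-membered ring without CO uptake.
- The twisted, bulky aroate may migrate too slowly at a temperature the substrate tolerates.
- Fallback: known chemistry in which ring B is bought rather than built. It sets out from 13 and returns at 19.
- Methyl 2,4-dihydroxy-3,6-dimethylbenzoate F1, an article of commerce, is hydrolysed through its acylium ion in concentrated H2SO4 and poured on ice to give 2,4-dihydroxy-3,6-dimethylbenzoic acid F2.
- The carboxylate of F2 alone is benzylated with 2 and KHCO3 in DMF to give benzyl 2,4-dihydroxy-3,6-dimethylbenzoate F3.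
- Acid 13 is converted with trifluoroacetic anhydride in toluene into 2-benzyloxy-3-formyl-4-methoxy-6-methylbenzoic trifluoroacetic anhydride F4.
- F4 acylates the unchelated 4-OH of F3, because the 2-OH is hydrogen-bonded to the ester and flanked on both sides. This classical depside esterification gives 19, and step 11 follows unchanged.

**Risk 2, step 9.**
- What may go wrong: displacement at the crowded secondary centre may be sluggish. That leaves room for SN2′ leakage toward an allene, or for acyl transfer from the activated acid to the reduced azodicarboxylate.
- Fallback: the bond formed is changed from alkyl C–O to acyl C–O. It sets out from 13 and 6 and returns at 14.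
- Acid 13 with oxalyl chloride and catalytic DMF in CH2Cl2 gives 2-benzyloxy-3-formyl-4-methoxy-6-methylbenzoyl chloride F5.
- F5 acylates alcohol 6 in CH2Cl2 with pyridine and catalytic DMAP at 0 °C to give 14. These bases should be too weak to isomerise the enyne.

**Risk 3, step 5.**
- What may go wrong: C–C bond formation may be slow at the crowded C3 of an ester-chelated, deactivated chloromagnesium phenoxide. O-methoxymethylation may then take over on long heating.
- Fallback: the order of events and the type of formylation are both changed. It sets out from 7 and returns at 9, bypassing 8.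
- Methyl orsellinate 7 undergoes Rieche formylation with Cl2CHOMe and TiCl4 in CH2Cl2 at 0 °C. C3 lies ortho to both titanium-bound phenol oxygens, so the product should be methyl 3-formyl-2,4-dihydroxy-6-methylbenzoate F6.
- One equivalent of MeI with K2CO3 in acetone then methylates the less hindered 4-OH of F6 to give 9. The 2-OH sits between ester and aldehyde and is hydrogen-bonded.

**Further compounds**
F1 | step 10 | methyl 2,4-dihydroxy-3,6-dimethylbenzoate (bought) | COC(=O)c1c(C)cc(O)c(C)c1O
F2 | step 10 | 2,4-dihydroxy-3,6-dimethylbenzoic acid | Cc1cc(O)c(C)c(O)c1C(=O)O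
F3 | step 10 | benzyl 2,4-dihydroxy-3,6-dimethylbenzoate | Cc1cc(O)c(C)c(O)c1C(=O)OCc1ccccc1
F4 | step 10 | 2-benzyloxy-3-formyl-4-methoxy-6-methylbenzoic trifluoroacetic anhydride | COc1cc(C)c(C(=O)OC(=O)C(F)(F)F)c(OCc2ccccc2)c1C=O
F5 | step 9 | 2-benzyloxy-3-formyl-4-methoxy-6-methylbenzoyl chloride | COc1cc(C)c(C(=O)Cl)c(OCc2ccccc2)c1C=O
F6 | step 5 | methyl 3-formyl-2,4-dihydroxy-6-methylbenzoate | COC(=O)c1c(C)cc(O)c(C=O)c1O
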